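## Retrosynthetic overview
1. Caraganin C ⇒ its bis(allyl ether) ⇒ O1–C2 bond (dehydrative closure of the pyran ring, the last ring-forming event) and C2–aryl bond (aryl Grignard reagent + chroman-2-ol).
2. Chroman-2-ol ⇒ trans-3-benzyl-4-styryl-dihydrocoumarin ⇒ C3–CH2Ar bond, made by alkylating the lactone enolate anti to the C4 group. The lactone is the first, temporary closure of the same ring and serves as the stereochemical template.
3. 4-Styryl-dihydrocoumarin ⇒ lactonisation/decarboxylation and C=O → (E)-CH=CH conversion of a malonate–chalcone adduct.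
4. Key disconnection C3–C4: catalytic enantioselective intermolecular Michael addition of dimethyl malonate to a chalcone, which itself comes from a Claisen–Schmidt aldol condensation.
5. Order of stereocentres: C4 (Michael addition) → C3 (relative to C4) → C2 (relative to C3). The target is (2R,3R,4R), that is 2,3-trans-3,4-trans.

Assumption: chroman numbering of the target (O1, C2, C3, C4; ring A = methoxy-bearing benzo ring) is used throughout, and the facial sense of the step 4 catalyst is taken by analogy with simple chalcones, so the equally available quinine-derived pseudoenantiomer is used if the antipode forms.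

## Route

**Step 1**
Reactants: 1 2-hydroxy-4-methoxybenzaldehyde
Product: 2 4-methoxy-2-(methoxymethoxy)benzaldehyde
Conditions: MOMCl, i-Pr2NEt, CH2Cl2, 0 °C → rt
Reagents that add atoms: chloromethyl methyl ether, COCCl
Why: Williamson-type O-alkylation masks the ring A phenol as an acetal that survives hydroxide, hydride and amine bases and stops the later 2-hydroxychalcone from closing to chromene or flavylium species; no stereocentre is formed.

**Step 2**
Reactants: 3 4'-hydroxyacetophenone
Product: 4 4'-(allyloxy)acetophenone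
Conditions: allyl bromide, K2CO3, acetone, reflux
Reagents that add atoms: allyl bromide, C=CCBr
Why: Williamson ether synthesis gives an allyl ether that tolerates every later acid, base, hydride and organometallic step and can be removed at the end under neutral conditions.

**Step 3**
Reactants: 2 4-methoxy-2-(methoxymethoxy)benzaldehyde; 4 4'-(allyloxy)acetophenone
Product: 6 (E)-1-[4-(allyloxy)phenyl]-3-[4-methoxy-2-(methoxymethoxy)phenyl]prop-2-en-1-one, via aldol adduct 5 (not isolated)
Conditions: KOH (40 % aq.), EtOH, rt, 24 h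
Reagents that add atoms: none
Why: In this Claisen–Schmidt crossed aldol condensation only the ketone can enolise and only the aldehyde is a good acceptor, and E1cB loss of water gives the conjugated E-enone.

**Step 4 (key step)**
Reactants: 6 chalcone; 7 dimethyl malonate
Product: 8 dimethyl 2-[(1R)-3-[4-(allyloxy)phenyl]-1-[4-methoxy-2-(methoxymethoxy)phenyl]-3-oxopropyl]malonate
Conditions: 7 (5 equiv), 1-[3,5-bis(trifluoromethyl)phenyl]-3-[(8R,9R)-6'-methoxycinchonan-9-yl]thiourea (from 9-amino-9-deoxy-epi-quinidine, 10 mol %), toluene (1 M), rt → 35 °C, 4–6 d; recrystallise to raise ee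
Reagents that add atoms: none
Why: In this intermolecular asymmetric Michael addition the thiourea hydrogen-bonds the enone carbonyl while the quinuclidine deprotonates the malonate, so the enolate reaches one face of the E-enone and sets C4 as R; from here on C4 is only β to carbonyl groups and cannot epimerise.

**Step 5**
Reactants: 8 Michael adduct
Product: 9 dimethyl 2-[(1R)-3-[4-(allyloxy)phenyl]-3-hydroxy-1-[4-methoxy-2-(methoxymethoxy)phenyl]propyl]malonate (about 1:1 at the carbinol carbon)
Conditions: NaBH4, CeCl3·7H2O, MeOH/THF, −20 → 0 °C, 20 min; pH 7 buffer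
Reagents that add atoms: none
Why: Luche reduction takes the aryl ketone chemoselectively over the esters under nearly neutral conditions that suppress δ-lactonisation; the new carbinol centre forms unselectively and is deleted in step 6.

**Step 6**
Reactants: 9 carbinol
Product: 11 dimethyl 2-[(1R,2E)-3-[4-(allyloxy)phenyl]-1-[4-methoxy-2-(methoxymethoxy)phenyl]prop-2-en-1-yl]malonate, via benzylic mesylate 10 (not isolated)
Conditions: MsCl, Et3N, CH2Cl2, 0 °C; then DBU, 0 → 40 °C
Reagents that add atoms: methanesulfonyl chloride, CS(=O)(=O)Cl (its atoms stay only in 10)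
Why: Sulfonylation followed by base-induced β-elimination of the very labile 4-alkoxybenzylic sulfonate can only remove a proton from the single adjacent CH2, so it gives the aryl-conjugated E-alkene without acid and without touching C4.

**Step 7**
Reactants: 11 styryl malonate
Product: 13 methyl (4R)-4-[(E)-2-[4-(allyloxy)phenyl]ethenyl]-7-methoxy-2-oxochromane-3-carboxylate (C3 labile; mostly 3,4-trans), via free phenol 12 (not isolated)
Conditions: HCl (0.15 M in MeOH), 45 °C, 2 h; evaporate; then Et3N (0.2 equiv), 5 Å MS, toluene, 60 °C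
Reagents that add atoms: none
Why: Acid-catalysed acetal exchange cleaves the aryl MOM ether far faster than dilute acid protonates a β-alkyl-4-alkoxystyrene, and amine-catalysed transesterification then lactonises the phenol onto the activated malonate ester, forming the pyranone ring with C4 untouched.

**Step 8**
Reactants: 13 lactone ester
Product: 14 (4S)-4-[(E)-2-[4-(allyloxy)phenyl]ethenyl]-7-methoxychroman-2-one
Conditions: LiCl (3 equiv), H2O (2 equiv), DMSO, 140 °C, 3 h
Reagents that add atoms: none
Why: In this Krapcho dealkoxycarbonylation chloride demethylates the β-dicarbonyl ester and the carboxylate loses CO2 under essentially neutral conditions well below the aryl allyl ether Claisen range; the C4 geometry is unchanged and the descriptor becomes S only because C3 is now CH2.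

**Step 9**
Reactants: 15 4-hydroxybenzaldehyde
Product: 16 4-(allyloxy)benzaldehyde
Conditions: allyl bromide, K2CO3, acetone, reflux
Reagents that add atoms: allyl bromide, C=CCBr
Why: Williamson ether synthesis installs the same final-stage protecting group as in step 2, so one operation will free both phenols.

**Step 10**
Reactants: 16 4-(allyloxy)benzaldehyde
Product: 17 [4-(allyloxy)phenyl]methanol
Conditions: NaBH4, MeOH, 0 °C
Reagents that add atoms: none
Why: This simple hydride reduction of an aromatic aldehyde leaves the allyl ether untouched.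

**Step 11**
Reactants: 17 [4-(allyloxy)phenyl]methanol
Product: 18 1-(allyloxy)-4-(bromomethyl)benzene
Conditions: PBr3 (0.4 equiv), Et2O, 0 °C; used at once
Reagents that add atoms: phosphorus tribromide, BrP(Br)Br
Why: Bromide displaces the phosphite ester of an activated benzylic alcohol cleanly (SN2) and gives a very reactive alkylating agent.

**Step 12**
Reactants: 14 4-styryl lactone; 18 benzylic bromide
Product: 20 (3R,4R)-3-[4-(allyloxy)benzyl]-4-[(E)-2-[4-(allyloxy)phenyl]ethenyl]-7-methoxychroman-2-one (3,4-trans), via lithium enolate 19 (not isolated)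
Conditions: LiN(SiMe3)2 (1.05 equiv), THF, −78 °C, 45 min; 18 (1.3 equiv), DMPU, −78 → −40 °C
Reagents that add atoms: lithium bis(trimethylsilyl)amide, [Li]N([Si](C)(C)C)[Si](C)(C)C (lithium stays only in 19)
Why: In this kinetic enolate alkylation the C4 styryl group sits pseudo-axial to avoid the peri hydrogen and blocks one face of the flat lactone enolate, so the bromide enters anti and sets C3 as R, trans to C4, which is also the more stable epimer.

**Step 13**
Reactants: 20 trans-lactone
Product: 21 (3R,4R)-3-[4-(allyloxy)benzyl]-4-[(E)-2-[4-(allyloxy)phenyl]ethenyl]-7-methoxychroman-2-ol (anomer mixture)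
Conditions: i-Bu2AlH (1.1 equiv), CH2Cl2, −78 °C
Reagents that add atoms: none
Why: Partial hydride reduction stops at the aluminium hemiacetal, which is stable at −78 °C; alkenes and ethers are inert, and the new anomeric centre is irrelevant because it is opened in step 14.

**Step 14**
Reactants: 21 lactol; 22 1-bromo-2,4-dimethoxybenzene
Product: 24 (2R,3R,4E)-2-[4-(allyloxy)benzyl]-5-[4-(allyloxy)phenyl]-1-(2,4-dimethoxyphenyl)-3-(2-hydroxy-4-methoxyphenyl)pent-4-en-1-ol (C1 epimers), via aryl Grignard reagent 23 (not isolated)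
Conditions: 22 (3.5 equiv), Mg, THF, reflux; then 21, THF, −20 → 0 °C; aq. NH4Cl
Reagents that add atoms: magnesium, [Mg] (stays only in 23)
Why: In this Grignard addition the magnesium lactolate opens to the phenoxide aldehyde, which is trapped faster than its α-centre can enolise at low temperature; the carbinol configuration need not be controlled because it is ionised in step 15.

**Step 15**
Reactants: 24 phenol carbinol
Product: 25 (2R,3R,4R)-3-[4-(allyloxy)benzyl]-4-[(E)-2-[4-(allyloxy)phenyl]ethenyl]-2-(2,4-dimethoxyphenyl)-7-methoxychromane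
Conditions: PPTS (0.2 equiv), 4 Å MS, CH2Cl2, rt
Reagents that add atoms: none
Why: In this intramolecular SN1 etherification (dehydrative cyclisation) mild acid ionises only the 2,4-dimethoxybenzylic alcohol, and the phenol captures the cation through the A(1,3)-minimised chair-like arrangement with aryl, benzyl and styryl groups all equatorial, so both carbinol epimers converge on the 2,3-trans (2R) chroman, which should also be the thermodynamic isomer.

**Step 16**
Reactants: 25 bis(allyl ether)
Product: 26 caraganin C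
Conditions: Pd(PPh3)4 (5 mol %), morpholine (6 equiv), THF, rt
Reagents that add atoms: none
Why: In this Tsuji–Trost deallylation zerovalent palladium ionises both aryl allyl ethers to π-allyl complexes that morpholine traps under neutral conditions, leaving the methyl ethers, the benzylic C2–O bond, the three stereocentres and the E-styrene untouched.

## Compound list
1 | 2-hydroxy-4-methoxybenzaldehyde | COc1ccc(C=O)c(O)c1 | starting material
2 | 4-methoxy-2-(methoxymethoxy)benzaldehyde | COCOc1cc(OC)ccc1C=O | intermediate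
3 | 4'-hydroxyacetophenone | CC(=O)c1ccc(O)cc1 | starting material
4 | 4'-(allyloxy)acetophenone | CC(=O)c1ccc(OCC=C)cc1 | intermediate
5 | 1-[4-(allyloxy)phenyl]-3-hydroxy-3-[4-methoxy-2-(methoxymethoxy)phenyl]propan-1-one | O=C(CC(O)c1ccc(OC)cc1OCOC)c1ccc(OCC=C)cc1 | intermediate (not isolated)
6 | (E)-1-[4-(allyloxy)phenyl]-3-[4-methoxy-2-(methoxymethoxy)phenyl]prop-2-en-1-one | O=C(/C=C/c1ccc(OC)cc1OCOC)c1ccc(OCC=C)cc1 | intermediate
7 | dimethyl malonate | COC(=O)CC(=O)OC | starting material
8 | dimethyl 2-[(1R)-3-[4-(allyloxy)phenyl]-1-[4-methoxy-2-(methoxymethoxy)phenyl]-3-oxopropyl]malonate | COC(=O)C(C(=O)OC)[C@@H](CC(=O)c1ccc(OCC=C)cc1)c1ccc(OC)cc1OCOC | intermediate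
9 | dimethyl 2-[(1R)-3-[4-(allyloxy)phenyl]-3-hydroxy-1-[4-methoxy-2-(methoxymethoxy)phenyl]propyl]malonate, carbinol epimers | COC(=O)C(C(=O)OC)[C@@H](CC(O)c1ccc(OCC=C)cc1)c1ccc(OC)cc1OCOC | intermediate
10 | methanesulfonate of 9 | COC(=O)C(C(=O)OC)[C@@H](CC(OS(C)(=O)=O)c1ccc(OCC=C)cc1)c1ccc(OC)cc1OCOC | intermediate (not isolated)
11 | dimethyl 2-[(1R,2E)-3-[4-(allyloxy)phenyl]-1-[4-methoxy-2-(methoxymethoxy)phenyl]prop-2-en-1-yl]malonate | COC(=O)C(C(=O)OC)[C@@H](/C=C/c1ccc(OCC=C)cc1)c1ccc(OC)cc1OCOC | intermediate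
12 | dimethyl 2-[(1R,2E)-3-[4-(allyloxy)phenyl]-1-(2-hydroxy-4-methoxyphenyl)prop-2-en-1-yl]malonate | COC(=O)C(C(=O)OC)[C@@H](/C=C/c1ccc(OCC=C)cc1)c1ccc(OC)cc1O | intermediate (not isolated)
13 | methyl (4R)-4-[(E)-2-[4-(allyloxy)phenyl]ethenyl]-7-methoxy-2-oxochromane-3-carboxylate, C3 labile | COC(=O)C1C(=O)Oc2cc(OC)ccc2[C@@H]1/C=C/c1ccc(OCC=C)cc1 | intermediate
14 | (4S)-4-[(E)-2-[4-(allyloxy)phenyl]ethenyl]-7-methoxychroman-2-one | O=C1C[C@@H](/C=C/c2ccc(OCC=C)cc2)c2ccc(OC)cc2O1 | intermediate
15 | 4-hydroxybenzaldehyde | O=Cc1ccc(O)cc1 | starting material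
16 | 4-(allyloxy)benzaldehyde | O=Cc1ccc(OCC=C)cc1 | intermediate
17 | [4-(allyloxy)phenyl]methanol | OCc1ccc(OCC=C)cc1 | intermediate
18 | 1-(allyloxy)-4-(bromomethyl)benzene | BrCc1ccc(OCC=C)cc1 | intermediate
19 | lithium enolate of 14 | [Li+].[O-]C1=C[C@@H](/C=C/c2ccc(OCC=C)cc2)c2ccc(OC)cc2O1 | intermediate (not isolated)
20 | (3R,4R)-3-[4-(allyloxy)benzyl]-4-[(E)-2-[4-(allyloxy)phenyl]ethenyl]-7-methoxychroman-2-one, 3,4-trans | COc1ccc2c(c1)OC(=O)[C@H](Cc1ccc(OCC=C)cc1)[C@H]2/C=C/c1ccc(OCC=C)cc1 | intermediate
21 | (3R,4R)-3-[4-(allyloxy)benzyl]-4-[(E)-2-[4-(allyloxy)phenyl]ethenyl]-7-methoxychroman-2-ol, anomers | COc1ccc2c(c1)OC(O)[C@H](Cc1ccc(OCC=C)cc1)[C@H]2/C=C/c1ccc(OCC=C)cc1 | intermediate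
22 | 1-bromo-2,4-dimethoxybenzene | COc1ccc(Br)c(OC)c1 | starting material
23 | 2,4-dimethoxyphenylmagnesium bromide | COc1ccc([Mg]Br)c(OC)c1 | intermediate (not isolated)
24 | (2R,3R,4E)-2-[4-(allyloxy)benzyl]-5-[4-(allyloxy)phenyl]-1-(2,4-dimethoxyphenyl)-3-(2-hydroxy-4-methoxyphenyl)pent-4-en-1-ol, C1 epimers | COc1ccc(c(OC)c1)C(O)[C@H](Cc1ccc(OCC=C)cc1)[C@@H](/C=C/c1ccc(OCC=C)cc1)c1ccc(OC)cc1O | intermediate
25 | (2R,3R,4R)-3-[4-(allyloxy)benzyl]-4-[(E)-2-[4-(allyloxy)phenyl]ethenyl]-2-(2,4-dimethoxyphenyl)-7-methoxychromane | COc1ccc2c(c1)O[C@@H](c1ccc(OC)cc1OC)[C@H](Cc1ccc(OCC=C)cc1)[C@H]2/C=C/c1ccc(OCC=C)cc1 | intermediate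
26 | caraganin C, (2R,3R,4R)-2-(2,4-dimethoxyphenyl)-3-(4-hydroxybenzyl)-4-[(E)-2-(4-hydroxyphenyl)ethenyl]-7-methoxychromane | COc1ccc2c(c1)O[C@@H](c1ccc(OC)cc1OC)[C@H](Cc1ccc(O)cc1)[C@H]2/C=C/c1ccc(O)cc1 | target

## Step count and risks
Total steps: 16. Longest linear sequence: 12 (steps 1, 3–8 and 12–16, from 1 to 26).

**Step 4 (rate and ee on an electron-rich, ortho-substituted chalcone).** The fallback sets out from 2 and rejoins at 9. It replaces hydrogen-bond catalysis on the enone with iminium catalysis on the enal, and the aryl ring arrives afterwards.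
- Aldehyde 2 is homologated with Ph3P=CHCHO (toluene, 80 °C) to (E)-3-[4-methoxy-2-(methoxymethoxy)phenyl]prop-2-enal F1.
- Malonate 7 is added with (S)-2-{bis[3,5-bis(trifluoromethyl)phenyl](trimethylsilyloxy)methyl}pyrrolidine (10 mol %, EtOH, rt).
- The silyloxy-diarylmethyl group shields one face of the E-iminium ion, which gives dimethyl 2-[(1R)-1-[4-methoxy-2-(methoxymethoxy)phenyl]-3-oxopropyl]malonate F2.
- F2 is treated at −78 °C with 2.2 equiv of 4-(allyloxy)phenylmagnesium bromide F3, made from commercial 1-(allyloxy)-4-bromobenzene and Mg. The first equivalent parks the malonate as its enolate and the second adds to the aldehyde, giving 9.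

**Step 12 (ketene-type decomposition or self-condensation of the aryl lactone enolate; diastereoselectivity).** The fallback sets out from 13 and rejoins at 20. It alkylates the soft β-dicarbonyl enolate before the ester is removed.
- Treating 13 with K2CO3 and 18 in acetone at rt places the benzyl group anti to the styryl group. The product is methyl (3R,4S)-3-[4-(allyloxy)benzyl]-4-[(E)-2-[4-(allyloxy)phenyl]ethenyl]-7-methoxy-2-oxochromane-3-carboxylate F4 (benzyl trans to styryl).
- LiCl/H2O/DMSO at 140 °C then removes the ester and gives 20 together with its 3,4-cis epimer (3S,4R)-3-[4-(allyloxy)benzyl]-4-[(E)-2-[4-(allyloxy)phenyl]ethenyl]-7-methoxychroman-2-one F5.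
- F5 is equilibrated to 20 with DBU in toluene. Only C3 is acidic, so C4 and the ee are safe.

**Step 15 (C2 diastereoselectivity; elimination of the cation).** The fallback sets out from 21 and rejoins at 25. It keeps the ring closed and forms the C2–aryl bond instead of the C2–O bond.
- Lactol 21 is acetylated (Ac2O, pyridine, DMAP) to (3R,4R)-3-[4-(allyloxy)benzyl]-4-[(E)-2-[4-(allyloxy)phenyl]ethenyl]-7-methoxychroman-2-yl acetate F6.
- F6 is ionised with BF3·OEt2 in CH2Cl2 at −78 °C in the presence of 1,3-dimethoxybenzene (1.2 equiv).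
- Friedel–Crafts attack through the arene 4-position on the cyclic oxocarbenium ion, anti to the C3 benzyl group, gives 25 directly.

## Further compounds
F1 | step 4 | (E)-3-[4-methoxy-2-(methoxymethoxy)phenyl]prop-2-enal | O=C/C=C/c1ccc(OC)cc1OCOC
F2 | step 4 | dimethyl 2-[(1R)-1-[4-methoxy-2-(methoxymethoxy)phenyl]-3-oxopropyl]malonate | COC(=O)C(C(=O)OC)[C@@H](CC=O)c1ccc(OC)cc1OCOC
F3 | step 4 | 4-(allyloxy)phenylmagnesium bromide | C=CCOc1ccc([Mg]Br)cc1
F4 | step 12 | methyl (3R,4S)-3-[4-(allyloxy)benzyl]-4-[(E)-2-[4-(allyloxy)phenyl]ethenyl]-7-methoxy-2-oxochromane-3-carboxylate | COc1ccc2c(c1)OC(=O)[C@](C(=O)OC)(Cc1ccc(OCC=C)cc1)[C@H]2/C=C/c1ccc(OCC=C)cc1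
F5 | step 12 | (3S,4R)-3-[4-(allyloxy)benzyl]-4-[(E)-2-[4-(allyloxy)phenyl]ethenyl]-7-methoxychroman-2-one | COc1ccc2c(c1)OC(=O)[C@@H](Cc1ccc(OCC=C)cc1)[C@H]2/C=C/c1ccc(OCC=C)cc1
F6 | step 15 | (3R,4R)-3-[4-(allyloxy)benzyl]-4-[(E)-2-[4-(allyloxy)phenyl]ethenyl]-7-methoxychroman-2-yl acetate | COc1ccc2c(c1)OC(OC(C)=O)[C@H](Cc1ccc(OCC=C)cc1)[C@H]2/C=C/c1ccc(OCC=C)cc1
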